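The route rests on not coupling the two flavones at all. The C6–C8 interflavone bond lies between four oxygen-bearing carbons (C5 and C7 of the 6-linked unit 1, C7 and C8a of the 8-linked unit 2), and ring A of unit 2 is a phloroglucinol with three unlike oxygens. That ring is therefore built around the bond: a thermal benzannulation joins an aryl triisopropylsiloxyalkyne, whose aryl group is ring A of unit 1, to 3-benzyloxycyclobutenone and gives in one operation the biaryl with free OH (later 7-OMe), OTIPS (later O1) and OBn (later 5-OH) already told apart. Both pyranone rings then close together from a bis-chalcone.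

Key step: step 6

Remark: the target SMILES fixes no configuration at the hindered C6–C8 biaryl axis, so the racemic mixture of atropisomers is taken as the target; 3-ethoxycyclobut-2-en-1-one is taken to be purchasable.

Step 1
Reactants: 1 3,5-bis(benzyloxy)phenol
Product: 3 2,6-bis(benzyloxy)-4-hydroxybenzaldehyde, via aryl iminium chloride 2 (not isolated)
Conditions: POCl3, DMF, MeCN, 0 °C to rt; then H2O, 40 °C
Reagents that add atoms: N,N-dimethylformamide CN(C)C=O (formyl carbon); water O (carbonyl oxygen)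
Why: Vilsmeier–Haack formylation is an electrophilic substitution that, by analogy with the corresponding dimethyl ether, should go mainly to the carbon para to the free hydroxyl between the two benzyloxy groups, and the minor hydrogen-bonded ortho-formyl isomer is less polar and should be removable by chromatography.

Step 2
Reactants: 3 2,6-bis(benzyloxy)-4-hydroxybenzaldehyde
Product: 4 2,6-bis(benzyloxy)-4-(triisopropylsilyloxy)benzaldehyde
Conditions: TIPSCl, imidazole, DMF, rt
Reagents that add atoms: chlorotriisopropylsilane CC(C)[Si](Cl)(C(C)C)C(C)C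
Why: Routine imidazole-mediated O-silylation of the unhindered para-phenol, the triisopropylsilyl ether being chosen because it should withstand organolithium reagents at low temperature and heating in toluene and is later removed together with the second silyl group.

Step 3
Reactants: 4 2,6-bis(benzyloxy)-4-(triisopropylsilyloxy)benzaldehyde
Product: 5 1,3-bis(benzyloxy)-2-ethynyl-5-(triisopropylsilyloxy)benzene
Conditions: TMSCHN2, LiN(iPr)2, THF, −78 °C to rt
Reagents that add atoms: (trimethylsilyl)diazomethane C[Si](C)(C)C=[N+]=[N-] (one carbon)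
Why: Colvin rearrangement, in which lithiated trimethylsilyldiazomethane adds to the aldehyde, Peterson-type loss of lithium trimethylsilanolate and then of N2 gives an alkylidene carbene, and its 1,2-shift delivers the terminal alkyne in one operation without touching the aryl silyl ether or the benzyl ethers.

Step 4
Reactants: 5 1,3-bis(benzyloxy)-2-ethynyl-5-(triisopropylsilyloxy)benzene
Product: 8 1,3-bis(benzyloxy)-5-(triisopropylsilyloxy)-2-[(triisopropylsilyloxy)ethynyl]benzene, via lithium acetylide 6 (not isolated), via lithium ynolate 7 (not isolated)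
Conditions: n-BuLi, THF, −78 °C; LiOOt-Bu (t-BuOOH + LiN(SiMe3)2), −78 to 0 °C; TIPSOTf, −78 to 0 °C; quick filtration through Et3N-deactivated silica
Reagents that add atoms: tert-butyl hydroperoxide CC(C)(C)OO (one oxygen, delivered as its lithium salt); triisopropylsilyl trifluoromethanesulfonate CC(C)[Si](OS(=O)(=O)C(F)(F)F)(C(C)C)C(C)C
Why: Established one-pot preparation of siloxyalkynes, in which the lithium acetylide is oxidised at its terminal carbon by the lithium peroxide to the ynolate and the bulky silyl triflate traps the ynolate on oxygen and not on carbon.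

Step 5
Reactants: 9 3-ethoxycyclobut-2-en-1-one
Product: 10 3-(benzyloxy)cyclobut-2-en-1-one
Conditions: BnOH (3 equiv), pyridinium p-toluenesulfonate (cat.), toluene, 40 °C, reduced pressure
Reagents that add atoms: benzyl alcohol OCc1ccccc1
Why: Acid-catalysed addition–elimination at the β-carbon of the vinylogous ester (vinylogous transesterification), pushed to the benzyl enol ether by excess benzyl alcohol and removal of the more volatile ethanol at a temperature below that of cyclobutenone ring opening.

Step 6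
Reactants: 8 1,3-bis(benzyloxy)-5-(triisopropylsilyloxy)-2-[(triisopropylsilyloxy)ethynyl]benzene; 10 3-(benzyloxy)cyclobut-2-en-1-one
Product: 15 2',4,6'-tris(benzyloxy)-4',6-bis(triisopropylsilyloxy)biphenyl-2-ol, via vinylketene 11 (not isolated), via vinylcyclobutenone 12 (not isolated), via dienylketene 13 (not isolated), via cyclohexadienone 14 (not isolated)
Conditions: toluene, 80 °C then 110 °C, sealed tube, 10 (1.5 equiv) added slowly
Reagents that add atoms: none
Why: Proposed new method: heating should open cyclobutenone 10 by 4π electrocyclic cleavage to the benzyloxy-substituted vinylketene 11, whose central sp carbon is attacked by the nucleophilic aryl-bearing carbon of the polarised siloxyalkyne 8 in a ketene–alkyne [2+2] cycloaddition, giving vinylcyclobutenone 12 (a transient four-membered ring closed by cycloaddition), which reopens to dienylketene 13. Ring A of unit 2 then closes by thermal 6π electrocyclisation of 13 (bond between the ketene carbon and the terminal methylene, C6–C7 of unit 2) and cyclohexadienone 14 tautomerises to phenol 15, so that in sum the two alkyne carbons are inserted between C1 and C2 of the cyclobutenone and the C7–C8 and C8a–C4a bonds of unit 2 are formed. The closest known reaction is the Danheiser benzannulation of alkyl- or aryl-substituted cyclobutenones with trialkylsiloxyalkynes, which gives resorcinol monosilyl ethers in the same way but has not been shown with a 3-alkoxycyclobutenone or with a 2,6-dioxygenated aryl siloxyalkyne. The only bond made at the crowded aryl-bearing carbon is to a linear ketene carbon from a linear alkyne, so the four flanking oxygens that would obstruct a biaryl coupling should not interfere. The selectivity needed is the regiochemistry of the [2+2] step, secured by the oxygen lone pair of the siloxyalkyne, which makes the aryl-bearing carbon the nucleophile and so places the aryl group between the new OH and the OTIPS group with OBn para to it. No stereocentre is created (12 is a transient racemate) and the biaryl axis still carries a symmetric ring at this stage.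

Step 7
Reactants: 15 2',4,6'-tris(benzyloxy)-4',6-bis(triisopropylsilyloxy)biphenyl-2-ol
Product: 16 2',4,6'-tris(benzyloxy)-2-methoxy-4',6-bis(triisopropylsilyloxy)biphenyl
Conditions: MeI, K2CO3, acetone, 50 °C
Reagents that add atoms: iodomethane CI
Why: Williamson O-methylation of the only free phenol with a weak base, which fixes the future 7-methoxy group of unit 2 and should leave both aryl silyl ethers in place.

Step 8
Reactants: 16 2',4,6'-tris(benzyloxy)-2-methoxy-4',6-bis(triisopropylsilyloxy)biphenyl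
Product: 17 2',4,6'-tris(benzyloxy)-6-methoxybiphenyl-2,4'-diol
Conditions: Bu4NF, AcOH, THF, 0 °C
Reagents that add atoms: none
Why: Fluoride-induced desilylation cleaves both aryl Si–O bonds, driven by the strong Si–F bond, while benzyl and methyl ethers are inert and acetic acid buffers the electron-rich phenoxides.

Step 9
Reactants: 17 2',4,6'-tris(benzyloxy)-6-methoxybiphenyl-2,4'-diol
Product: 18 2',4,6'-tris(benzyloxy)-6-methoxybiphenyl-2,4'-diyl diacetate
Conditions: Ac2O, pyridine, DMAP (cat.), CH2Cl2, rt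
Reagents that add atoms: acetic anhydride CC(=O)OC(C)=O
Why: Routine DMAP-catalysed O-acetylation of both phenols, which places exactly one acetyl group on each ring for the acyl migration that follows.

Step 10
Reactants: 18 2',4,6'-tris(benzyloxy)-6-methoxybiphenyl-2,4'-diyl diacetate
Product: 20 1,1'-[2',4,6'-tris(benzyloxy)-2,4'-dihydroxy-6-methoxybiphenyl-3,3'-diyl]diethanone, via bis(difluoroboron) chelate 19 (not isolated)
Conditions: BF3·OEt2 (4 equiv), ClCH2CH2Cl, 0 to 45 °C; then MeOH–H2O, 50 °C
Reagents that add atoms: none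
Why: Fries rearrangement, in which BF3 ionises each electron-rich aryl acetate and the acylium returns to the ring ortho to the phenolic oxygen (the only open ortho carbon, C4a, in ring A of unit 2 and either of two equivalent ortho carbons in ring A of unit 1), where capture as a difluoroboron chelate should favour ortho over para attack and keep the Lewis acid away from the benzyl ethers; the biaryl axis becomes stereogenic here and forms as a racemate.

Step 11
Reactants: 20 1,1'-[2',4,6'-tris(benzyloxy)-2,4'-dihydroxy-6-methoxybiphenyl-3,3'-diyl]diethanone; 21 4-methoxybenzaldehyde (3 equiv)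
Product: 22 (2E,2'E)-1,1'-[2',4,6'-tris(benzyloxy)-2,4'-dihydroxy-6-methoxybiphenyl-3,3'-diyl]bis[3-(4-methoxyphenyl)prop-2-en-1-one]
Conditions: KOH, EtOH–H2O, rt to 40 °C; then dilute HCl
Reagents that add atoms: none
Why: Double Claisen–Schmidt condensation, in which each methyl ketone enolate adds to the non-enolisable aldehyde and the aldol dehydrates to the conjugated enone with the thermodynamically favoured E geometry.

Step 12
Reactants: 22 (2E,2'E)-1,1'-[2',4,6'-tris(benzyloxy)-2,4'-dihydroxy-6-methoxybiphenyl-3,3'-diyl]bis[3-(4-methoxyphenyl)prop-2-en-1-one]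
Product: 23 5,7-bis(benzyloxy)-6-[5-(benzyloxy)-7-methoxy-2-(4-methoxyphenyl)-4-oxo-4H-chromen-8-yl]-2-(4-methoxyphenyl)-4H-chromen-4-one
Conditions: I2 (cat.), DMSO, 120 °C
Reagents that add atoms: none
Why: Iodine-catalysed oxidative cyclisation of 2'-hydroxychalcones in DMSO, in which each phenol adds to its enone (6-endo oxa-Michael addition) and iodination–elimination with DMSO as terminal oxidant gives the flavone, only the wanted pyranone being possible because the other oxygen ortho to each ketone is benzylated.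

Step 13
Reactants: 23 5,7-bis(benzyloxy)-6-[5-(benzyloxy)-7-methoxy-2-(4-methoxyphenyl)-4-oxo-4H-chromen-8-yl]-2-(4-methoxyphenyl)-4H-chromen-4-one
Product: 24 5,7-dihydroxy-6-[5-hydroxy-7-methoxy-2-(4-methoxyphenyl)-4-oxo-4H-chromen-8-yl]-2-(4-methoxyphenyl)-4H-chromen-4-one (CNP0146326.0)
Conditions: H2 (1 atm), Pd/C, THF–MeOH, rt
Reagents that add atoms: none
Why: Catalytic hydrogenolysis of the three aryl benzyl ethers over palladium on carbon, conditions under which aryl methyl ethers and the flavone nucleus are normally retained.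

Compound list
1 | 3,5-bis(benzyloxy)phenol | Oc1cc(OCc2ccccc2)cc(OCc2ccccc2)c1 | starting material
2 | aryl iminium chloride, N-[2,6-bis(benzyloxy)-4-hydroxybenzylidene]-N-methylmethanaminium chloride | C[N+](C)=Cc1c(OCc2ccccc2)cc(O)cc1OCc1ccccc1.[Cl-] | intermediate (not isolated)
3 | 2,6-bis(benzyloxy)-4-hydroxybenzaldehyde | O=Cc1c(OCc2ccccc2)cc(O)cc1OCc1ccccc1 | intermediate
4 | 2,6-bis(benzyloxy)-4-(triisopropylsilyloxy)benzaldehyde | O=Cc1c(OCc2ccccc2)cc(O[Si](C(C)C)(C(C)C)C(C)C)cc1OCc1ccccc1 | intermediate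
5 | 1,3-bis(benzyloxy)-2-ethynyl-5-(triisopropylsilyloxy)benzene | C#Cc1c(OCc2ccccc2)cc(O[Si](C(C)C)(C(C)C)C(C)C)cc1OCc1ccccc1 | intermediate
6 | lithium acetylide of 5 | [Li]C#Cc1c(OCc2ccccc2)cc(O[Si](C(C)C)(C(C)C)C(C)C)cc1OCc1ccccc1 | intermediate (not isolated)
7 | lithium ynolate, lithium 2-[2,6-bis(benzyloxy)-4-(triisopropylsilyloxy)phenyl]ethynolate | [Li]OC#Cc1c(OCc2ccccc2)cc(O[Si](C(C)C)(C(C)C)C(C)C)cc1OCc1ccccc1 | intermediate (not isolated)
8 | 1,3-bis(benzyloxy)-5-(triisopropylsilyloxy)-2-[(triisopropylsilyloxy)ethynyl]benzene | CC(C)[Si](C(C)C)(C(C)C)OC#Cc1c(OCc2ccccc2)cc(O[Si](C(C)C)(C(C)C)C(C)C)cc1OCc1ccccc1 | intermediate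
9 | 3-ethoxycyclobut-2-en-1-one | CCOC1=CC(=O)C1 | starting material
10 | 3-(benzyloxy)cyclobut-2-en-1-one | O=C1CC(OCc2ccccc2)=C1 | intermediate
11 | vinylketene, 3-(benzyloxy)buta-1,3-dien-1-one | C=C(OCc1ccccc1)C=C=O | intermediate (not isolated)
12 | vinylcyclobutenone, 2-[2,6-bis(benzyloxy)-4-(triisopropylsilyloxy)phenyl]-4-[1-(benzyloxy)ethenyl]-3-(triisopropylsilyloxy)cyclobut-2-en-1-one (racemic) | C=C(OCc1ccccc1)C1C(=O)C(c2c(OCc3ccccc3)cc(O[Si](C(C)C)(C(C)C)C(C)C)cc2OCc2ccccc2)=C1O[Si](C(C)C)(C(C)C)C(C)C | intermediate (not isolated)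
13 | dienylketene, (3E)-2-[2,6-bis(benzyloxy)-4-(triisopropylsilyloxy)phenyl]-5-(benzyloxy)-3-(triisopropylsilyloxy)hexa-1,3,5-trien-1-one (ketene and benzyloxyvinyl groups cis across the central C=C) | C=C(OCc1ccccc1)/C=C(/O[Si](C(C)C)(C(C)C)C(C)C)C(=C=O)c1c(OCc2ccccc2)cc(O[Si](C(C)C)(C(C)C)C(C)C)cc1OCc1ccccc1 | intermediate (not isolated)
14 | cyclohexadienone, 2-[2,6-bis(benzyloxy)-4-(triisopropylsilyloxy)phenyl]-5-(benzyloxy)-3-(triisopropylsilyloxy)cyclohexa-2,4-dien-1-one | O=C1CC(OCc2ccccc2)=CC(O[Si](C(C)C)(C(C)C)C(C)C)=C1c1c(OCc2ccccc2)cc(O[Si](C(C)C)(C(C)C)C(C)C)cc1OCc1ccccc1 | intermediate (not isolated)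
15 | 2',4,6'-tris(benzyloxy)-4',6-bis(triisopropylsilyloxy)biphenyl-2-ol | Oc1cc(OCc2ccccc2)cc(O[Si](C(C)C)(C(C)C)C(C)C)c1-c1c(OCc2ccccc2)cc(O[Si](C(C)C)(C(C)C)C(C)C)cc1OCc1ccccc1 | intermediate
16 | 2',4,6'-tris(benzyloxy)-2-methoxy-4',6-bis(triisopropylsilyloxy)biphenyl | COc1cc(OCc2ccccc2)cc(O[Si](C(C)C)(C(C)C)C(C)C)c1-c1c(OCc2ccccc2)cc(O[Si](C(C)C)(C(C)C)C(C)C)cc1OCc1ccccc1 | intermediate
17 | 2',4,6'-tris(benzyloxy)-6-methoxybiphenyl-2,4'-diol | COc1cc(OCc2ccccc2)cc(O)c1-c1c(OCc2ccccc2)cc(O)cc1OCc1ccccc1 | intermediate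
18 | 2',4,6'-tris(benzyloxy)-6-methoxybiphenyl-2,4'-diyl diacetate | COc1cc(OCc2ccccc2)cc(OC(C)=O)c1-c1c(OCc2ccccc2)cc(OC(C)=O)cc1OCc1ccccc1 | intermediate
19 | bis(difluoroboron) chelate of 20 (each ketone oxygen and adjacent phenolic oxygen bridged by BF2) | COc1cc(OCc3ccccc3)c2c(O[B-](F)(F)[O+]=C2C)c1-c1c(OCc2ccccc2)cc2O[B-](F)(F)[O+]=C(C)c2c1OCc1ccccc1 | intermediate (not isolated)
20 | 1,1'-[2',4,6'-tris(benzyloxy)-2,4'-dihydroxy-6-methoxybiphenyl-3,3'-diyl]diethanone (racemic axis) | COc1cc(OCc2ccccc2)c(C(C)=O)c(O)c1-c1c(OCc2ccccc2)cc(O)c(C(C)=O)c1OCc1ccccc1 | intermediate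
21 | 4-methoxybenzaldehyde | COc1ccc(C=O)cc1 | starting material
22 | (2E,2'E)-1,1'-[2',4,6'-tris(benzyloxy)-2,4'-dihydroxy-6-methoxybiphenyl-3,3'-diyl]bis[3-(4-methoxyphenyl)prop-2-en-1-one] (racemic axis) | COc1cc(OCc2ccccc2)c(C(=O)/C=C/c2ccc(OC)cc2)c(O)c1-c1c(OCc2ccccc2)cc(O)c(C(=O)/C=C/c2ccc(OC)cc2)c1OCc1ccccc1 | intermediate
23 | 5,7-bis(benzyloxy)-6-[5-(benzyloxy)-7-methoxy-2-(4-methoxyphenyl)-4-oxo-4H-chromen-8-yl]-2-(4-methoxyphenyl)-4H-chromen-4-one (racemic axis) | COc1cc(OCc2ccccc2)c2c(=O)cc(-c3ccc(OC)cc3)oc2c1-c1c(OCc2ccccc2)cc2oc(-c3ccc(OC)cc3)cc(=O)c2c1OCc1ccccc1 | intermediate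
24 | 5,7-dihydroxy-6-[5-hydroxy-7-methoxy-2-(4-methoxyphenyl)-4-oxo-4H-chromen-8-yl]-2-(4-methoxyphenyl)-4H-chromen-4-one, CNP0146326.0 (racemic axis) | COc1ccc(-c2cc(=O)c3c(O)c(-c4c(OC)cc(O)c5c(=O)cc(-c6ccc(OC)cc6)oc45)c(O)cc3o2)cc1 | target

Total step count: 13.
Longest linear sequence: 12 steps, from 1 to 24 through steps 1 to 4 and 6 to 13; step 5 is a one-step side branch.

Steps most likely to fail

Step 6. The donor-stabilised cyclobutenone may open too slowly, so that the sensitive siloxyalkyne decomposes first, or the vinylketene may be drained by dimerisation or by O-acylation of the phenolic product. The fallback gives up the ring construction and makes the biaryl bond by known cross-coupling, setting out from 1 and coming back at 17. Compound 1 would be silylated (TIPSCl, imidazole) to 1,3-bis(benzyloxy)-5-(triisopropylsilyloxy)benzene F1, lithiated between the two benzyloxy groups (n-BuLi, THF, 0 °C; the bulky silyl ether neither directs nor leaves room beside it) and trapped with 2-isopropoxy-4,4,5,5-tetramethyl-1,3,2-dioxaborolane to give 2-[2,6-bis(benzyloxy)-4-(triisopropylsilyloxy)phenyl]-4,4,5,5-tetramethyl-1,3,2-dioxaborolane F2. Separately, purchased phloroglucinol would be protected twice (MOMCl, iPr2NEt) to 3,5-bis(methoxymethoxy)phenol F3 and benzylated (BnBr, K2CO3) to 1-(benzyloxy)-3,5-bis(methoxymethoxy)benzene F4. Directed lithiation between the two acetal oxygens (n-BuLi, THF, 0 °C) and quenching with I2 would then give 5-(benzyloxy)-2-iodo-1,3-bis(methoxymethoxy)benzene F5. Suzuki–Miyaura coupling of F2 with F5 (Pd(OAc)2, SPhos, K3PO4, toluene–H2O, 100 °C), the established way to tetra-ortho-alkoxy biaryls, should give 2',4,6'-tris(benzyloxy)-2,6-bis(methoxymethoxy)-4'-(triisopropylsilyloxy)biphenyl F6. HCl in MeOH would remove both acetals to give 2',4,6'-tris(benzyloxy)-4'-(triisopropylsilyloxy)biphenyl-2,6-diol F7. Its two hydroxyls are equivalent, so methylation with one equivalent of MeI (K2CO3, acetone; recovered diol recycled) would give 2',4,6'-tris(benzyloxy)-6-methoxy-4'-(triisopropylsilyloxy)biphenyl-2-ol F8, and Bu4NF then gives 17.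

Step 10. The Lewis acid may cleave or shift benzyl ethers on these phloroglucinol rings, and in ring A of unit 2 the acyl group may go to the para carbon C6 instead of C4a. The fallback avoids acid and electrophilic acylation, setting out from 17 and coming back at 20. Magnesium-mediated ortho-formylation (MgCl2, Et3N, paraformaldehyde, MeCN, reflux; Casnati–Skattebøl conditions, strictly ortho to each phenoxide) should give 2',4,6'-tris(benzyloxy)-2,4'-dihydroxy-6-methoxybiphenyl-3,3'-dicarbaldehyde F9. Excess MeMgBr (THF, 0 °C) would give the bis-carbinol 1,1'-[2',4,6'-tris(benzyloxy)-2,4'-dihydroxy-6-methoxybiphenyl-3,3'-diyl]diethanol F10 as a diastereomer mixture. This would be oxidised crude with MnO2 in CH2Cl2 to 20.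

Step 5. The strained vinylogous ester may hydrolyse or oligomerise under acid before the exchange is complete. The fallback replaces the equilibrium exchange by O-alkylation of the free enol, setting out from 9 and coming back at 10. Cold dilute aqueous HCl would hydrolyse 9 to cyclobutane-1,3-dione F11, a strongly acidic enol, which would be O-benzylated under Mitsunobu conditions (BnOH, PPh3, diisopropyl azodicarboxylate, THF, 0 °C) to 10.

Further compounds
F1 | step 6 | 1,3-bis(benzyloxy)-5-(triisopropylsilyloxy)benzene | CC(C)[Si](Oc1cc(OCc2ccccc2)cc(OCc2ccccc2)c1)(C(C)C)C(C)C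
F2 | step 6 | 2-[2,6-bis(benzyloxy)-4-(triisopropylsilyloxy)phenyl]-4,4,5,5-tetramethyl-1,3,2-dioxaborolane | CC(C)[Si](Oc1cc(OCc2ccccc2)c(B2OC(C)(C)C(C)(C)O2)c(OCc2ccccc2)c1)(C(C)C)C(C)C
F3 | step 6 | 3,5-bis(methoxymethoxy)phenol | COCOc1cc(O)cc(OCOC)c1
F4 | step 6 | 1-(benzyloxy)-3,5-bis(methoxymethoxy)benzene | COCOc1cc(OCc2ccccc2)cc(OCOC)c1
F5 | step 6 | 5-(benzyloxy)-2-iodo-1,3-bis(methoxymethoxy)benzene | COCOc1cc(OCc2ccccc2)cc(OCOC)c1I
F6 | step 6 | 2',4,6'-tris(benzyloxy)-2,6-bis(methoxymethoxy)-4'-(triisopropylsilyloxy)biphenyl | COCOc1cc(OCc2ccccc2)cc(OCOC)c1-c1c(OCc2ccccc2)cc(O[Si](C(C)C)(C(C)C)C(C)C)cc1OCc1ccccc1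
F7 | step 6 | 2',4,6'-tris(benzyloxy)-4'-(triisopropylsilyloxy)biphenyl-2,6-diol | Oc1cc(OCc2ccccc2)cc(O)c1-c1c(OCc2ccccc2)cc(O[Si](C(C)C)(C(C)C)C(C)C)cc1OCc1ccccc1
F8 | step 6 | 2',4,6'-tris(benzyloxy)-6-methoxy-4'-(triisopropylsilyloxy)biphenyl-2-ol | COc1cc(OCc2ccccc2)cc(O)c1-c1c(OCc2ccccc2)cc(O[Si](C(C)C)(C(C)C)C(C)C)cc1OCc1ccccc1
F9 | step 10 | 2',4,6'-tris(benzyloxy)-2,4'-dihydroxy-6-methoxybiphenyl-3,3'-dicarbaldehyde | COc1cc(OCc2ccccc2)c(C=O)c(O)c1-c1c(OCc2ccccc2)cc(O)c(C=O)c1OCc1ccccc1
F10 | step 10 | 1,1'-[2',4,6'-tris(benzyloxy)-2,4'-dihydroxy-6-methoxybiphenyl-3,3'-diyl]diethanol (diastereomer mixture) | COc1cc(OCc2ccccc2)c(C(C)O)c(O)c1-c1c(OCc2ccccc2)cc(O)c(C(C)O)c1OCc1ccccc1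
F11 | step 5 | cyclobutane-1,3-dione | O=C1CC(=O)C1
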